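**Retrosynthetic overview**

1. The last C–C bond made is C7'–C8' of the side chain, by a Zweifel olefination (1,2-boronate shift, then anti elimination) between (E)-dec-1-enyllithium and a primary alkyl pinacol boronate that already carries ring A with all three stereocentres. One operation joins the halves, sets the 8'Z olefin and expels boron.
2. Enabling feature: the C7'H2–C8'H=C9'H unit, a cis-1,2-dialkylethene held seven methylenes away from ring A (the cyclohexenone). The C1 carbonyl of ring A is stored as the C1=C2 silyl enol ether, which hides it from the organolithium and is afterwards oxidised to the C2=C3 enone.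
3. C6–C1' bond: B-alkyl Suzuki–Miyaura coupling of a 2-iodocyclohexenone with a heptane-1,7-diyl linchpin carrying two different borons (the 9-BBN end couples, the pinacol boronate end is kept for the key step).
4. Stereochemistry: C4 is set by a CBS reduction; C5 and C6 are relayed from it in one OsO4 dihydroxylation anti to the C4 silyl ether.
5. Rings: ring A is bought in the starting enone ketal. The only ring closed on the way is the temporary dioxolane over O5/O6 (step 8), opened in the last step.

Key step: step 11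

Remark: ring A is discussed with the numbering of the target (C1 carbonyl carbon, C6 quaternary carbinol carbon) and the side chain is numbered C1'–C17' outward from C6.

**Route**

Step 1
Reactants: 1 1,4-dioxaspiro[4.5]dec-6-en-8-one
Product: 2 (S)-1,4-dioxaspiro[4.5]dec-6-en-8-ol
Conditions: (R)-2-methyl-CBS-oxazaborolidine (0.2 equiv), catecholborane (1.5 equiv), toluene, −78 °C; aq. NaOH work-up
Reagents that add atoms: none
Why: Corey–Bakshi–Shibata reduction, in which the oxazaborolidine binds the ketone with the alkenyl flank (made bulkier by the spiro ketal) as the large group and delivers hydride 1,2 to one face, which should set the future C4 as S.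

Step 2
Reactants: 2 (S)-1,4-dioxaspiro[4.5]dec-6-en-8-ol
Product: 3 (S)-8-(tert-butyldimethylsilyloxy)-1,4-dioxaspiro[4.5]dec-6-ene
Conditions: TBSCl, imidazole, DMF, rt
Reagents that add atoms: tert-butyldimethylsilyl chloride CC(C)(C)[Si](C)(C)Cl
Why: Standard silylation of a secondary allylic alcohol; the stereocentre is not involved.

Step 3
Reactants: 3 (S)-8-(tert-butyldimethylsilyloxy)-1,4-dioxaspiro[4.5]dec-6-ene
Product: 4 (S)-4-(tert-butyldimethylsilyloxy)cyclohex-2-en-1-one
Conditions: PPTS (cat.), acetone/H2O, 45 °C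
Reagents that add atoms: water O
Why: Mild acid hydrolysis of an allylic ketal, which should unmask the ketone at the former ketal carbon (transposed enone) while the silyl ether and its stereocentre stay intact.

Step 4
Reactants: 4 (S)-4-(tert-butyldimethylsilyloxy)cyclohex-2-en-1-one
Product: 5 (S)-4-(tert-butyldimethylsilyloxy)-2-iodocyclohex-2-en-1-one
Conditions: I2, pyridine/CH2Cl2, 0 °C to rt
Reagents that add atoms: iodine II
Why: α-Iodination of an enone by the iodine/pyridine protocol (conjugate addition of pyridine, iodination of the enolate, elimination), which should place iodine at C2 only.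

Step 5
Reactants: 6 7-bromohept-1-ene
Product: 8 2-(hept-6-en-1-yl)-4,4,5,5-tetramethyl-1,3,2-dioxaborolane, via hept-6-enylmagnesium bromide 7 (not isolated)
Conditions: Mg, THF, rt; then 2-isopropoxy-4,4,5,5-tetramethyl-1,3,2-dioxaborolane, −78 °C to rt; aq. HCl work-up
Reagents that add atoms: 2-isopropoxy-4,4,5,5-tetramethyl-1,3,2-dioxaborolane CC(C)OB1OC(C)(C)C(C)(C)O1
Why: Grignard formation and borylation with an alkoxy pinacol borate, a routine way to a primary alkyl pinacol boronate.

Step 6
Reactants: 8 2-(hept-6-en-1-yl)-4,4,5,5-tetramethyl-1,3,2-dioxaborolane; 5 (S)-4-(tert-butyldimethylsilyloxy)-2-iodocyclohex-2-en-1-one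
Product: 10 (S)-4-(tert-butyldimethylsilyloxy)-2-[7-(4,4,5,5-tetramethyl-1,3,2-dioxaborolan-2-yl)heptyl]cyclohex-2-en-1-one, via 9-[7-(pinacolboryl)heptyl]-9-borabicyclo[3.3.1]nonane 9 (not isolated)
Conditions: 8, 9-BBN, THF, rt; then 5, Pd(dppf)Cl2 (5 mol%), AsPh3, Cs2CO3, DMF/H2O, rt
Reagents that add atoms: none
Why: Anti-Markovnikov hydroboration of the terminal olefin and B-alkyl Suzuki–Miyaura coupling with the α-iodoenone; the B-alkyl-9-BBN transmetalates at room temperature under aqueous carbonate whereas the primary alkyl pinacol boronate does not, so the second boron should be carried through.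

Step 7
Reactants: 10 (S)-4-(tert-butyldimethylsilyloxy)-2-[7-(pinacolboryl)heptyl]cyclohex-2-en-1-one
Product: 11 (2R,3R,4S)-4-(tert-butyldimethylsilyloxy)-2,3-dihydroxy-2-[7-(4,4,5,5-tetramethyl-1,3,2-dioxaborolan-2-yl)heptyl]cyclohexan-1-one
Conditions: OsO4 (5 mol%), NMO (1.3 equiv), acetone/H2O, rt
Reagents that add atoms: osmium tetroxide O=[Os](=O)(=O)=O; N-methylmorpholine N-oxide C[N+]1([O-])CCOCC1; water O
Why: Upjohn dihydroxylation, in which OsO4 adds suprafacially to the enone olefin from the face anti to the allylic C4 silyloxy group (the empirical rule for osmylation of allylic ethers), so that C5 and C6 should be set together in one event (5-OH trans to 4-O, 6-OH cis to 5-OH); the alkyl pinacol boronate is expected to resist the N-oxide at room temperature.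

Step 8
Reactants: 11 (2R,3R,4S)-4-(tert-butyldimethylsilyloxy)-2,3-dihydroxy-2-[7-(pinacolboryl)heptyl]cyclohexan-1-one
Product: 12 (2R,3R,4S)-4-(tert-butyldimethylsilyloxy)-2,3-(isopropylidenedioxy)-2-[7-(4,4,5,5-tetramethyl-1,3,2-dioxaborolan-2-yl)heptyl]cyclohexan-1-one (cis-fused acetonide)
Conditions: 2,2-dimethoxypropane, PPTS (cat.), CH2Cl2, rt
Reagents that add atoms: 2,2-dimethoxypropane COC(C)(C)OC
Why: Acid-catalysed transacetalisation, which should close the five-membered dioxolane readily because the tertiary and secondary hydroxyls are cis.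

Step 9
Reactants: 12 (2R,3R,4S)-4-(tert-butyldimethylsilyloxy)-2,3-(isopropylidenedioxy)-2-[7-(pinacolboryl)heptyl]cyclohexan-1-one
Product: 13 (4S,5R,6R)-1,4-bis(tert-butyldimethylsilyloxy)-5,6-(isopropylidenedioxy)-6-[7-(4,4,5,5-tetramethyl-1,3,2-dioxaborolan-2-yl)heptyl]cyclohex-1-ene
Conditions: TBSOTf, Et3N, CH2Cl2, 0 °C
Reagents that add atoms: tert-butyldimethylsilyl trifluoromethanesulfonate CC(C)(C)[Si](C)(C)OS(=O)(=O)C(F)(F)F
Why: Soft enolisation with a silyl triflate and an amine; C6 is quaternary, so only the C1=C2 enol ether can form, which masks the carbonyl for step 11 and is the handle for step 12.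

Step 10
Reactants: 14 dec-1-yne
Product: 16 (E)-1-iododec-1-ene, via (E)-dec-1-enylzirconocene chloride 15 (not isolated)
Conditions: Cp2Zr(H)Cl, THF, rt; then I2, 0 °C
Reagents that add atoms: iodine II
Why: Hydrozirconation of a terminal alkyne is syn and places zirconium at the terminal carbon, and iodinolysis of the C–Zr bond proceeds with retention, which should give the E-iodide.

Step 11
Reactants: 16 (E)-1-iododec-1-ene; 13 (4S,5R,6R)-1,4-bis(tert-butyldimethylsilyloxy)-5,6-(isopropylidenedioxy)-6-[7-(pinacolboryl)heptyl]cyclohex-1-ene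
Product: 20 (4S,5R,6R)-1,4-bis(tert-butyldimethylsilyloxy)-6-[(Z)-heptadec-8-en-1-yl]-5,6-(isopropylidenedioxy)cyclohex-1-ene, via (E)-dec-1-enyllithium 17 (not isolated), via lithium alkenylboronate complex 18 (not isolated), via anti β-iodoalkylboronate 19 (not isolated)
Conditions: 16, t-BuLi (2.0 equiv), Et2O, −78 °C; 13, THF, −78 °C; I2 (no excess), MeOH, −78 °C; NaOMe, MeOH, −78 to 0 °C
Reagents that add atoms: none
Why: Zweifel olefination (1,2-metallate rearrangement of an alkenylboronate complex): (E)-dec-1-enyllithium, formed from 16 by iodine–lithium exchange with retention, adds to the boron of 13 to give complex 18; iodine activates the alkenyl group as an iodonium ion and the primary C7' carbon migrates from boron to C8' anti to the forming C–I bond (19); methoxide then triggers anti elimination of boron and iodide, so that the E-alkenyl precursor should emerge as the Z-olefin. The closest known reaction type is the iodine/methoxide coupling of primary alkyl pinacol boronic esters with E-alkenyllithiums to give Z-1,2-dialkylethenes. No ring is closed and no permanent stereocentre is formed; the two transient centres of 19 are fixed relative to each other by the anti addition and are destroyed in the anti elimination, and this pairing is what controls the olefin geometry. The step needs the organolithium to attack boron only, which is secured because the single carbonyl of ring A is stored as the C1=C2 silyl enol ether and the remaining groups are a silyl ether and an acetal; it needs a single migrating group, which is secured because the pinacol oxygens do not migrate; and it needs iodine to choose the alkenylboronate over the enol ether, which is secured by the far higher nucleophilicity of the anionic complex at −78 °C and by using iodine without excess. The three stereocentres of ring A lie seven methylenes from the reacting atoms and should not be touched.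

Step 12
Reactants: 20 (4S,5R,6R)-1,4-bis(tert-butyldimethylsilyloxy)-6-[(Z)-heptadec-8-en-1-yl]-5,6-(isopropylidenedioxy)cyclohex-1-ene
Product: 21 (4S,5R,6R)-4-(tert-butyldimethylsilyloxy)-6-[(Z)-heptadec-8-en-1-yl]-5,6-(isopropylidenedioxy)cyclohex-2-en-1-one
Conditions: Pd(OAc)2 (1.1 equiv), MeCN, rt
Reagents that add atoms: none
Why: Saegusa–Ito oxidation, in which palladium diacetate engages the electron-rich enol ether in preference to the isolated olefin, forms the oxa-π-allyl species and undergoes β-hydride elimination toward C3, which should give the C2=C3 enone.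

Step 13
Reactants: 21 (4S,5R,6R)-4-(tert-butyldimethylsilyloxy)-6-[(Z)-heptadec-8-en-1-yl]-5,6-(isopropylidenedioxy)cyclohex-2-en-1-one
Product: 22 pleiogenone A, (4S,5R,6R)-6-[(Z)-heptadec-8-en-1-yl]-4,5,6-trihydroxycyclohex-2-en-1-one
Conditions: TFA/H2O/THF (4:1:1), 0 °C to rt
Reagents that add atoms: none
Why: Aqueous acid hydrolysis of the acetonide and of the secondary silyl ether in one operation; none of the three carbinol centres is epimerisable under these conditions and the Z-olefin is inert.

**Compound list**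

1 | 1,4-dioxaspiro[4.5]dec-6-en-8-one | O=C1C=CC2(CC1)OCCO2 | starting material
2 | (S)-1,4-dioxaspiro[4.5]dec-6-en-8-ol | O[C@@H]1C=CC2(CC1)OCCO2 | intermediate
3 | (S)-8-(tert-butyldimethylsilyloxy)-1,4-dioxaspiro[4.5]dec-6-ene | CC(C)(C)[Si](C)(C)O[C@@H]1C=CC2(CC1)OCCO2 | intermediate
4 | (S)-4-(tert-butyldimethylsilyloxy)cyclohex-2-en-1-one | O=C1C=C[C@@H](O[Si](C)(C)C(C)(C)C)CC1 | intermediate
5 | (S)-4-(tert-butyldimethylsilyloxy)-2-iodocyclohex-2-en-1-one | O=C1C(I)=C[C@@H](O[Si](C)(C)C(C)(C)C)CC1 | intermediate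
6 | 7-bromohept-1-ene | C=CCCCCCBr | starting material
7 | hept-6-enylmagnesium bromide | C=CCCCCC[Mg]Br | intermediate (not isolated)
8 | 2-(hept-6-en-1-yl)-4,4,5,5-tetramethyl-1,3,2-dioxaborolane | C=CCCCCCB1OC(C)(C)C(C)(C)O1 | intermediate
9 | 9-[7-(4,4,5,5-tetramethyl-1,3,2-dioxaborolan-2-yl)heptyl]-9-borabicyclo[3.3.1]nonane | CC1(C)OB(OC1(C)C)CCCCCCCB2C3CCCC2CCC3 | intermediate (not isolated)
10 | (S)-4-(tert-butyldimethylsilyloxy)-2-[7-(pinacolboryl)heptyl]cyclohex-2-en-1-one | CC1(C)OB(OC1(C)C)CCCCCCCC2=C[C@@H](O[Si](C)(C)C(C)(C)C)CCC2=O | intermediate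
11 | (2R,3R,4S)-4-(tert-butyldimethylsilyloxy)-2,3-dihydroxy-2-[7-(pinacolboryl)heptyl]cyclohexan-1-one | CC1(C)OB(OC1(C)C)CCCCCCC[C@]2(O)C(=O)CC[C@H](O[Si](C)(C)C(C)(C)C)[C@H]2O | intermediate
12 | (2R,3R,4S)-4-(tert-butyldimethylsilyloxy)-2,3-(isopropylidenedioxy)-2-[7-(pinacolboryl)heptyl]cyclohexan-1-one | CC1(C)OB(OC1(C)C)CCCCCCC[C@]2(OC(C)(C)O3)C(=O)CC[C@H](O[Si](C)(C)C(C)(C)C)[C@H]23 | intermediate
13 | (4S,5R,6R)-1,4-bis(tert-butyldimethylsilyloxy)-5,6-(isopropylidenedioxy)-6-[7-(pinacolboryl)heptyl]cyclohex-1-ene | CC1(C)OB(OC1(C)C)CCCCCCC[C@]2(OC(C)(C)O3)C(O[Si](C)(C)C(C)(C)C)=CC[C@H](O[Si](C)(C)C(C)(C)C)[C@H]23 | intermediate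
14 | dec-1-yne | CCCCCCCCC#C | starting material
15 | (E)-dec-1-enylzirconocene chloride (cyclopentadienyl rings drawn σ-bonded) | CCCCCCCC/C=C/[Zr](Cl)(C1C=CC=C1)C1C=CC=C1 | intermediate (not isolated)
16 | (E)-1-iododec-1-ene | CCCCCCCC/C=C/I | intermediate
17 | (E)-dec-1-enyllithium | CCCCCCCC/C=C/[Li] | intermediate (not isolated)
18 | lithium [(E)-dec-1-enyl](alkyl)pinacolatoborate, the boronate complex of 13 | [Li+].CCCCCCCC/C=C/[B-]1(OC(C)(C)C(C)(C)O1)CCCCCCC[C@]2(OC(C)(C)O3)C(O[Si](C)(C)C(C)(C)C)=CC[C@H](O[Si](C)(C)C(C)(C)C)[C@H]23 | intermediate (not isolated)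
19 | anti β-iodoalkylboronate (C8' boryl, C9' iodo; one of the two anti adducts drawn, the other has both new centres inverted) | CCCCCCCC[C@@H](I)[C@H](B1OC(C)(C)C(C)(C)O1)CCCCCCC[C@]2(OC(C)(C)O3)C(O[Si](C)(C)C(C)(C)C)=CC[C@H](O[Si](C)(C)C(C)(C)C)[C@H]23 | intermediate (not isolated)
20 | (4S,5R,6R)-1,4-bis(tert-butyldimethylsilyloxy)-6-[(Z)-heptadec-8-en-1-yl]-5,6-(isopropylidenedioxy)cyclohex-1-ene | CCCCCCCC/C=C\CCCCCCC[C@]1(OC(C)(C)O2)C(O[Si](C)(C)C(C)(C)C)=CC[C@H](O[Si](C)(C)C(C)(C)C)[C@H]12 | intermediate
21 | (4S,5R,6R)-4-(tert-butyldimethylsilyloxy)-6-[(Z)-heptadec-8-en-1-yl]-5,6-(isopropylidenedioxy)cyclohex-2-en-1-one | CCCCCCCC/C=C\CCCCCCC[C@]1(OC(C)(C)O2)C(=O)C=C[C@H](O[Si](C)(C)C(C)(C)C)[C@H]12 | intermediate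
22 | pleiogenone A, (4S,5R,6R)-6-[(Z)-heptadec-8-en-1-yl]-4,5,6-trihydroxycyclohex-2-en-1-one | CCCCCCCC/C=C\CCCCCCC[C@]1(O)C(=O)C=C[C@H](O)[C@H]1O | target

**Summary**

Total step count: 13. Longest linear sequence: 11 steps (steps 1–4, 6–9, 11–13); steps 5 and 10 prepare the two side fragments.

**Steps most likely to fail**

Step 11. The silyl enol ether may be iodinated or methanolysed in competition with the boronate complex, or complex formation may be incomplete, which would lower the yield and the Z purity. Fallback, a stereoretentive palladium cross-coupling in place of the boronate rearrangement, setting out from 12 and 14: 12 is treated with KHF2 (MeOH/H2O, rt) to give the potassium trifluoroborate F1. Dec-1-yne 14 is iodinated (N-iodosuccinimide, AgNO3 cat., acetone) to 1-iododec-1-yne F2, which is reduced with diimide (2-nitrobenzenesulfonyl hydrazide, Et3N) to (Z)-1-iododec-1-ene F3. Suzuki–Miyaura coupling of F1 with F3 (Pd(dppf)Cl2, Cs2CO3, toluene/H2O, 80 °C) should give, with retention of the olefin geometry, (2R,3R,4S)-4-(tert-butyldimethylsilyloxy)-2-[(Z)-heptadec-8-en-1-yl]-2,3-(isopropylidenedioxy)cyclohexan-1-one F4. Silylation as in step 9 (TBSOTf, Et3N) comes back to the route at 20.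

Step 7. The dihydroxylation of the electron-poor trisubstituted enone may be slow enough for the N-oxide to oxidise the C–B bond. Fallback, in which boron is introduced only after the oxidation, setting out from 5 and 6: 7-bromohept-1-ene 6 is hydroborated with 9-BBN to 9-(7-bromoheptyl)-9-borabicyclo[3.3.1]nonane F5, which is coupled with 5 under the conditions of step 6 to (S)-2-(7-bromoheptyl)-4-(tert-butyldimethylsilyloxy)cyclohex-2-en-1-one F6. Dihydroxylation as in step 7 should give the bromo diol F7 and acetonide formation as in step 8 the bromo acetonide F8. Copper-catalysed borylation of the primary bromide (CuI, PPh3, LiOMe, bis(pinacolato)diboron, DMF, rt) comes back to the route at 12.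

Step 12. The palladium hydride released in the oxidation may isomerise or shift the remote Z-olefin, or the hindered silyl enol ether may react sluggishly. Fallback, a selenoxide elimination, setting out from 20: PhSeCl (1.0 equiv, THF, −78 °C; the enol ether reacts far faster than the isolated olefin) should give the α-phenylselanyl ketone F9 (C2 epimers). Oxidation with NaIO4 (NaHCO3, THF/H2O, rt) and syn elimination of the selenoxide toward C3 come back to the route at 21.

**Further compounds**

F1 | step 11 | potassium trifluoro{7-[(1R,2R,3S)-3-(tert-butyldimethylsilyloxy)-1,2-(isopropylidenedioxy)-6-oxocyclohexyl]heptyl}borate | [K+].F[B-](F)(F)CCCCCCC[C@]1(OC(C)(C)O2)C(=O)CC[C@H](O[Si](C)(C)C(C)(C)C)[C@H]12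
F2 | step 11 | 1-iododec-1-yne | CCCCCCCCC#CI
F3 | step 11 | (Z)-1-iododec-1-ene | CCCCCCCC/C=C\I
F4 | step 11 | (2R,3R,4S)-4-(tert-butyldimethylsilyloxy)-2-[(Z)-heptadec-8-en-1-yl]-2,3-(isopropylidenedioxy)cyclohexan-1-one | CCCCCCCC/C=C\CCCCCCC[C@]1(OC(C)(C)O2)C(=O)CC[C@H](O[Si](C)(C)C(C)(C)C)[C@H]12
F5 | step 7 | 9-(7-bromoheptyl)-9-borabicyclo[3.3.1]nonane | BrCCCCCCCB1C2CCCC1CCC2
F6 | step 7 | (S)-2-(7-bromoheptyl)-4-(tert-butyldimethylsilyloxy)cyclohex-2-en-1-one | BrCCCCCCCC1=C[C@@H](O[Si](C)(C)C(C)(C)C)CCC1=O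
F7 | step 7 | (2R,3R,4S)-2-(7-bromoheptyl)-4-(tert-butyldimethylsilyloxy)-2,3-dihydroxycyclohexan-1-one | BrCCCCCCC[C@]1(O)C(=O)CC[C@H](O[Si](C)(C)C(C)(C)C)[C@H]1O
F8 | step 7 | (2R,3R,4S)-2-(7-bromoheptyl)-4-(tert-butyldimethylsilyloxy)-2,3-(isopropylidenedioxy)cyclohexan-1-one | BrCCCCCCC[C@]1(OC(C)(C)O2)C(=O)CC[C@H](O[Si](C)(C)C(C)(C)C)[C@H]12
F9 | step 12 | (4S,5R,6R)-4-(tert-butyldimethylsilyloxy)-6-[(Z)-heptadec-8-en-1-yl]-5,6-(isopropylidenedioxy)-2-(phenylselanyl)cyclohexan-1-one (C2 epimers) | CCCCCCCC/C=C\CCCCCCC[C@]1(OC(C)(C)O2)C(=O)C([Se]c3ccccc3)C[C@H](O[Si](C)(C)C(C)(C)C)[C@H]12
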